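Ring A (C1–C5, C10) is read as a cyclohexene made by a catalytic enantioselective Diels–Alder reaction that exploits the adjacency of quaternary C4 (CH3, CH2O) and the ring-fusion CH C5. Methacrolein supplies C3–C4 with C18 and C19 (as CHO); a 1-vinylcyclohexene whose ring is ring B (C7 ketal) supplies C2–C1–C10–C5. One operation forms C2–C3 and C4–C5 and sets C4 and C5. The remaining C1=C10 alkene then takes the angular C20 from the face of the C19 hydroxyl. The C7 ketone relays C9 (cuprate anti to C20) and C8 (trans-diaxial hydration). The Z-coumarate is built last by esterification and Suzuki coupling.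

Key step: step 2

Remark: atoms carry labdane numbers (ring A: C1–C5, C10; ring B: C5–C10; C17 on C8, C18 and C19 on C4, C20 on C10, side chain C11–C16); the target as drawn is (4R,5S,8R,9R,10R), a trans-decalin with C19 cis to C20, the C9 chain trans to C20 and the 8-OH cis to C20.

Assumption: the (R)-configured oxazaborolidinium ion is taken to expose the enal face that gives (4R)-5, following the formyl C–H···O organisation model for 2-substituted acroleins; the enantiomeric catalyst would be used if the sense proved opposite.

Step 1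
Reactants: 1 1,4-dioxaspiro[4.5]dec-7-en-8-yl trifluoromethanesulfonate; 2 potassium trifluoro(vinyl)borate
Product: 3 8-vinyl-1,4-dioxaspiro[4.5]dec-7-ene
Conditions: PdCl2(dppf) (3 mol%), Et3N, n-PrOH, 80 °C
Reagents that add atoms: none
Why: Suzuki–Miyaura coupling of an alkenyl triflate with a vinylborate should give the 1-vinylcyclohexene diene without touching the dioxolane; no stereocentre is formed.

Step 2
Reactants: 3 8-vinyl-1,4-dioxaspiro[4.5]dec-7-ene; 4 methacrolein
Product: 5 (4R,5S)-octalin aldehyde
Conditions: (R)-3,3-diphenyl-1-(2-methylphenyl)tetrahydro-1H,3H-pyrrolo[1,2-c][1,3,2]oxazaborole (20 mol%) activated with Tf2NH (18 mol%), CH2Cl2, −78 °C → −40 °C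
Reagents that add atoms: none
Why: The s-trans enal bound to the chiral oxazaborolidinium ion adds across the s-cis diene in a concerted, asynchronous [4+2] cycloaddition; the closest known reaction type is the catalytic enantioselective Diels–Alder reaction of 2-substituted acroleins with 1-vinylcycloalkene dienes. Ring A is closed in the cycloaddition mode, suprafacial on both partners, so that C2–C3 and C4–C5 arise in one transition state. The quaternary C4 is set by the catalyst, which shields one face of the coordinated enal. C5 is set relative to C4 by the endo orientation of the formyl group, which places CHO cis to ring-B carbon C6 and therefore trans to H-5. The step needs "ortho" regioselectivity (C4 to ring carbon C5, C3 to the vinyl terminus C2), which the large HOMO coefficient at the unsubstituted vinyl terminus and the large LUMO coefficient at the enal β-carbon should secure under Lewis-acid activation. It also needs the dioxolane and the C1=C10 alkene to survive, which the low temperature should secure.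

Step 3
Reactants: 5 (4R,5S)-octalin aldehyde
Product: 6 (4R,5S)-octalin alcohol
Conditions: NaBH4, MeOH, 0 °C
Reagents that add atoms: none
Why: Hydride reduction of the neopentyl aldehyde should give the primary C19 alcohol that steers the next step; no new stereocentre is formed.

Step 4
Reactants: 6 (4R,5S)-octalin alcohol
Product: 7 1,10-methano alcohol (cyclopropane)
Conditions: Et2Zn, CH2I2, CH2Cl2, 0 °C → rt
Reagents that add atoms: diiodomethane, ICI
Why: In this hydroxyl-directed Simmons–Smith cyclopropanation the zinc alkoxide of the axial C19 hydroxymethyl group lies over C10 and should deliver the methylene to the C1=C10 face cis to C19 and anti to H-5, which fixes the C10 configuration.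

Step 5
Reactants: 7 1,10-methano alcohol (cyclopropane)
Product: 9 (4R,5S,10S)-trans-decalin hydroxy ketone, via dioxolane alcohol 8 (not isolated)
Conditions: H2 (4 atm), PtO2, AcOH, rt; filtration; then 1 M HCl, THF, rt
Reagents that add atoms: water, O
Why: Catalytic hydrogenolysis of the ring-fused cyclopropane should cleave the least hindered C1–CH2 bond, so the methylene becomes the angular C20 methyl with C10 unchanged (trans ring fusion, C20 cis to C19); acid hydrolysis of the dioxolane then frees the C7 ketone.

Step 6
Reactants: 9 (4R,5S,10S)-trans-decalin hydroxy ketone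
Product: 10 TBS ether of 9
Conditions: TBSCl, imidazole, DMF, rt
Reagents that add atoms: tert-butyl(chloro)dimethylsilane, CC(C)(C)[Si](C)(C)Cl
Why: Silylation of the primary C19 hydroxyl protects it from the oxidant, the organometallics and Tf2O used next; no stereocentre is touched.

Step 7
Reactants: 10 TBS ether of 9
Product: 11 C8=C9 enone
Conditions: IBX, DMSO/toluene, 70 °C
Reagents that add atoms: none
Why: IBX dehydrogenation of the ketone should run through the enol towards C8, because enolisation towards C6 is hindered by the quaternary C4 next to C5; this gives the C8=C9 enone.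

Step 8
Reactants: 11 C8=C9 enone; 12 (4-bromobut-1-yn-1-yl)trimethylsilane
Product: 14 8-methyl-9-[4-(trimethylsilyl)but-3-ynyl] ketone, via bromomagnesium enolate 13 (not isolated)
Conditions: 12, Mg, THF; CuBr·SMe2, −40 °C; 11, −78 °C → −30 °C; then MeI, HMPA, −30 °C → 0 °C
Reagents that add atoms: iodomethane, CI
Why: In this organocopper conjugate addition with enolate C-methylation the cuprate should attack C9 axially, anti to the axial C20 methyl, so the chain is trans to C20; the regiospecific enolate is methylated at C8, whose configuration is erased in step 9.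

Step 9
Reactants: 14 8-methyl-9-[4-(trimethylsilyl)but-3-ynyl] ketone
Product: 15 C7=C8 enol triflate
Conditions: Tf2O, 2,6-di-tert-butyl-4-methylpyridine, CH2Cl2, 0 °C → rt
Reagents that add atoms: trifluoromethanesulfonic anhydride, O=S(=O)(OS(=O)(=O)C(F)(F)F)C(F)(F)F
Why: Enol triflate formation under equilibrating conditions should favour the more substituted C7=C8 enol, since the alternative C6=C7 enol is strained against the C4 substituents.

Step 10
Reactants: 15 C7=C8 enol triflate
Product: 16 C7=C8 alkene
Conditions: Pd(OAc)2 (5 mol%), PPh3, HCO2H, Bu3N, DMF, 60 °C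
Reagents that add atoms: none
Why: Palladium-catalysed formate reduction of the alkenyl triflate should replace OTf by H and leave the trisubstituted alkene with the methyl on C8; the hindered silylalkyne should be left alone.

Step 11
Reactants: 16 C7=C8 alkene
Product: 18 silyl-protected (4R,5S,8R,9R,10R)-8-ol, via organomercurial 17 (not isolated)
Conditions: Hg(OAc)2, THF/H2O, 0 °C → rt; then 3 M NaOH, NaBH4, 0 °C
Reagents that add atoms: water, O
Why: Oxymercuration–demercuration hydrates the alkene in the Markovnikov sense by anti addition; trans-diaxial opening of the mercurinium ion should put water on the tertiary C8 along the axial line, so the 8-OH is axial, cis to C20 and trans to the C9 chain.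

Step 12
Reactants: 18 silyl-protected (4R,5S,8R,9R,10R)-8-ol
Product: 19 alkyne diol
Conditions: TBAF, THF, 0 °C → rt
Reagents that add atoms: none
Why: Fluoride cleaves both the alkynyl C–Si bond and the primary silyl ether, freeing the terminal alkyne and the C19 hydroxyl in one operation; no stereocentre is touched.

Step 13
Reactants: 19 alkyne diol; 20 ethylene
Product: 21 diene diol
Conditions: ethylene (1 atm), second-generation Grubbs catalyst RuCl2(H2IMes)(PCy3)(=CHPh) (5 mol%), CH2Cl2, rt → 40 °C
Reagents that add atoms: none
Why: Enyne cross-metathesis of the terminal alkyne with ethylene should give the 2-substituted buta-1,3-diene (C13=C16, C14=C15) directly and tolerates the free hydroxyls.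

Step 14
Reactants: 21 diene diol; 22 (Z)-3-iodoprop-2-enoic acid
Product: 23 19-[(Z)-3-iodoacrylate]
Conditions: EDC·HCl, DMAP (0.1 equiv), CH2Cl2, 0 °C, dark
Reagents that add atoms: none
Why: Carbodiimide (Steglich) esterification should acylate the primary C19 hydroxyl and leave the hindered tertiary 8-OH; the Z geometry of the iodoacrylate should hold at 0 °C.

Step 15
Reactants: 23 19-[(Z)-3-iodoacrylate]; 24 (4-hydroxyphenyl)boronic acid
Product: 25 target cis-4-hydroxycinnamate
Conditions: Pd(PPh3)4 (5 mol%), 2 M aq. Na2CO3, THF, rt, dark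
Reagents that add atoms: none
Why: Suzuki–Miyaura coupling of the alkenyl iodide should proceed with retention of the Z geometry and tolerates the free phenol, the tertiary alcohol and the diene, so no protecting group remains to be removed.

Compound list

1 | 1,4-dioxaspiro[4.5]dec-7-en-8-yl trifluoromethanesulfonate | O=S(=O)(OC1=CCC2(CC1)OCCO2)C(F)(F)F | starting material
2 | potassium trifluoro(vinyl)borate | [K+].C=C[B-](F)(F)F | starting material
3 | 8-vinyl-1,4-dioxaspiro[4.5]dec-7-ene (ring-B diene; ketal carbon is C7) | C=CC1=CCC2(CC1)OCCO2 | intermediate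
4 | methacrolein (2-methylprop-2-enal) | CC(=C)C=O | starting material
5 | (4R,5S)-octalin aldehyde: C1=C10 alkene, C4 bearing CH3 and CHO with CHO trans to H-5, C7 ethylene ketal | C1C2=CCC[C@@](C)(C=O)[C@H]2CC3(OCCO3)C1 | intermediate
6 | (4R,5S)-octalin alcohol: as 5 with CH2OH on C4 | C1C2=CCC[C@@](C)(CO)[C@H]2CC3(OCCO3)C1 | intermediate
7 | 1,10-methano alcohol: cyclopropane across C1–C10 of 6, methylene cis to the CH2OH group | C1[C@@]23C[C@H]3CC[C@@](C)(CO)[C@H]2CC4(OCCO4)C1 | intermediate
8 | (4R,5S,10S)-7,7-ethylenedioxy-4-(hydroxymethyl)-4,10-dimethyl-trans-decalin (C19 cis to C20) | C1[C@]2(C)CCC[C@@](C)(CO)[C@H]2CC3(OCCO3)C1 | intermediate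
9 | (4R,5S,10S)-4-(hydroxymethyl)-4,10-dimethyl-trans-decalin-7-one | C1[C@]2(C)CCC[C@@](C)(CO)[C@H]2CC(=O)C1 | intermediate
10 | tert-butyldimethylsilyl ether of 9 | C1[C@]2(C)CCC[C@@](C)(CO[Si](C)(C)C(C)(C)C)[C@H]2CC(=O)C1 | intermediate
11 | C8=C9 enone of 10 (C7 ketone conjugated with C8=C9) | O=C1C=C[C@]2(C)CCC[C@@](C)(CO[Si](C)(C)C(C)(C)C)[C@H]2C1 | intermediate
12 | (4-bromobut-1-yn-1-yl)trimethylsilane | C[Si](C)(C)C#CCCBr | starting material
13 | bromomagnesium C7–C8 enolate carrying the 9-[4-(trimethylsilyl)but-3-ynyl] chain trans to C20 | C[Si](C)(C)C#CCC[C@@H]1[C@]2(C)CCC[C@@](C)(CO[Si](C)(C)C(C)(C)C)[C@H]2CC(O[Mg]Br)=C1 | intermediate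
14 | 8-methyl-9-[4-(trimethylsilyl)but-3-ynyl]-7-ketone (chain trans to C20; drawn as the equatorial 8-methyl epimer, the other epimer converges in step 9) | C[Si](C)(C)C#CCC[C@@H]1[C@]2(C)CCC[C@@](C)(CO[Si](C)(C)C(C)(C)C)[C@H]2CC(=O)[C@@H]1C | intermediate
15 | C7=C8 enol triflate (triflate on C7, methyl on C8) | C[Si](C)(C)C#CCC[C@@H]1[C@]2(C)CCC[C@@](C)(CO[Si](C)(C)C(C)(C)C)[C@H]2CC(OS(=O)(=O)C(F)(F)F)=C1C | intermediate
16 | C7=C8 alkene (methyl on C8) | C[Si](C)(C)C#CCC[C@@H]1[C@]2(C)CCC[C@@](C)(CO[Si](C)(C)C(C)(C)C)[C@H]2CC=C1C | intermediate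
17 | 7-(acetoxymercurio)-8-ol, Hg and OH trans-diaxial | C[Si](C)(C)C#CCC[C@@H]1[C@]2(C)CCC[C@@](C)(CO[Si](C)(C)C(C)(C)C)[C@H]2C[C@H]([Hg]OC(C)=O)[C@@]1(C)O | intermediate
18 | (4R,5S,8R,9R,10R)-8-ol with C19 OTBS and silylated alkyne chain (8-OH cis to C20, trans to the C9 chain) | C[Si](C)(C)C#CCC[C@@H]1[C@]2(C)CCC[C@@](C)(CO[Si](C)(C)C(C)(C)C)[C@H]2CC[C@@]1(C)O | intermediate
19 | (4R,5S,8R,9R,10R)-9-(but-3-ynyl)-8,19-diol | C#CCC[C@@H]1[C@]2(C)CCC[C@@](C)(CO)[C@H]2CC[C@@]1(C)O | intermediate
20 | ethylene | C=C | starting material
21 | (4R,5S,8R,9R,10R)-labda-13(16),14-diene-8,19-diol | C=CC(=C)CC[C@@H]1[C@]2(C)CCC[C@@](C)(CO)[C@H]2CC[C@@]1(C)O | intermediate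
22 | (Z)-3-iodoprop-2-enoic acid | OC(=O)/C=C\I | starting material
23 | 19-[(Z)-3-iodoacrylate] of 21 | C=CC(=C)CC[C@@H]1[C@]2(C)CCC[C@@](C)(COC(=O)/C=C\I)[C@H]2CC[C@@]1(C)O | intermediate
24 | (4-hydroxyphenyl)boronic acid | OB(O)c1ccc(O)cc1 | starting material
25 | (4R,5S,8R,9R,10R)-8-hydroxylabda-13(16),14-dien-19-yl (Z)-3-(4-hydroxyphenyl)prop-2-enoate | C=CC(=C)CC[C@@H]1[C@]2(C)CCC[C@@](C)(COC(=O)/C=C\c3ccc(O)cc3)[C@H]2CC[C@@]1(C)O | target

Total step count: 15. Longest linear sequence: 15 steps (from 1 to 25); all other partners are commercial.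

Steps most likely to fail

Step 4. Methylene delivery may not follow the remote (bishomoallylic) C19 hydroxyl and may instead occur on the more open face syn to H-5, which after hydrogenolysis would give the cis ring fusion; the hindered trisubstituted alkene may also react sluggishly. The fallback sets out from alcohol 6 and builds the quaternary centre by radical chemistry instead of carbenoid delivery. Iron-hydride hydrogen-atom-transfer hydromethylation (Fe(acac)3, PhSiH3, formaldehyde 2,4,6-trimethylbenzenesulfonylhydrazone made from the hydrazide and paraformaldehyde, THF/MeOH) should generate the tertiary C10 radical, whose axial trapping anti to H-5 by the hydrazone carbon would give the sulfonylhydrazide F1. Warming with Et3N in MeOH expels sulfinate and dinitrogen to leave the angular methyl. The route is rejoined at dioxolane alcohol 8, which is hydrolysed to 9 as in the second stage of step 5.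

Step 2. Enantioface discrimination or endo selectivity may erode with the α-branched enal, and the strongly acidic catalyst may open the dioxolane. The fallback sets out from diene 3 and methacrolein 4 and separates the cycloaddition from the source of absolute configuration. An achiral Me2AlCl-promoted Diels–Alder reaction (CH2Cl2, −78 °C) would give 5 together with its enantiomer F2, and NaBH4 would then give 6 together with its enantiomer F3. Esterification with (S)-2-methoxy-2-phenylacetic acid (DCC, DMAP) would give the diastereomeric esters F4 (from 6) and F5 (from F3), to be separated by chromatography. Methanolysis of F4 (K2CO3, MeOH) returns the route at alcohol 6.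

Step 11. Hg(OAc)2 may attack the silylalkyne or add only slowly to the hindered trisubstituted alkene, so chemoselectivity may be lost. The fallback sets out from alkene 16 and replaces mercury by a halohydrin–epoxide–hydride sequence governed by the same trans-diaxial rule. NBS in aqueous DME should give the trans-diaxial 7-bromo-8-ol F6. LiAlH4 in THF should then close the alkoxide onto C7 to give the 7,8-epoxide F7 on the face of C20 and open it by hydride attack at C7. The route is rejoined at tertiary alcohol 18.

Further compounds

F1 | step 4 | N'-[(10-yl)methyl]-2,4,6-trimethylbenzenesulfonohydrazide of the trans-decalin dioxolane alcohol (CH2NHNHSO2Ar on C10, cis to C19) | C1[C@]2(CNNS(=O)(=O)c3c(C)cc(C)cc3C)CCC[C@@](C)(CO)[C@H]2CC4(OCCO4)C1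
F2 | step 2 | (4S,5R)-octalin aldehyde (enantiomer of 5) | C1C2=CCC[C@](C)(C=O)[C@@H]2CC3(OCCO3)C1
F3 | step 2 | (4S,5R)-octalin alcohol (enantiomer of 6) | C1C2=CCC[C@](C)(CO)[C@@H]2CC3(OCCO3)C1
F4 | step 2 | (S)-2-methoxy-2-phenylacetate of 6 | C1C2=CCC[C@@](C)(COC(=O)[C@@H](OC)c3ccccc3)[C@H]2CC4(OCCO4)C1
F5 | step 2 | (S)-2-methoxy-2-phenylacetate of F3 | C1C2=CCC[C@](C)(COC(=O)[C@@H](OC)c3ccccc3)[C@@H]2CC4(OCCO4)C1
F6 | step 11 | 7-bromo-8-ol from 16 (Br on C7 and OH on C8 trans-diaxial, OH cis to C20) | C[Si](C)(C)C#CCC[C@@H]1[C@]2(C)CCC[C@@](C)(CO[Si](C)(C)C(C)(C)C)[C@H]2C[C@H](Br)[C@@]1(C)O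
F7 | step 11 | 7,8-epoxide from F6 (oxygen cis to C20) | C[Si](C)(C)C#CCC[C@@H]1[C@]2(C)CCC[C@@](C)(CO[Si](C)(C)C(C)(C)C)[C@H]2C[C@H]3O[C@]31C
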